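## Structural features

Selaginellin A is organised around a central benzene, ring A, with four different substituents on four adjacent carbons: methyl on C1, a (4-hydroxyphenyl)ethynyl group on C2, the quinone methide carbon Cq on C3 and a 4-hydroxyphenyl ring on C4; C5 and C6 bear hydrogen. Cq is a fully substituted sp2 carbon joining ring A, an unsubstituted phenyl ring and a cyclohexa-2,5-dien-1-one ring; the dienone is symmetric, so the exocyclic double bond has no geometry and the target has no stereocentre, hence no adjacent stereocentres to relate. The fragile groups are the para-quinone methide (electrophilic at Cq, in equilibrium with its hydrate, the triaryl carbinol), the diarylalkyne (open to acid addition and to attack by a neighbouring hydroxyl) and the two free phenols. The quinone methide is therefore carried as the Cq carbinol, and the three phenolic oxygens as methyl ethers, until the last step. The real difficulty is ring A itself: four contiguous substituents must be placed without regiochemical error, and the most crowded bond, C3–Cq, lies between the alkyne-bearing C2 and the aryl-bearing C4. The feature exploited is that, at the carbinol level, the oxygen on Cq is separated from C2 only by Cq and C3, so one silicon atom can bridge that oxygen and C2 in a five-membered ring (Si, O, Cq, C3, C2). A silicon-bound propyne (C1–C2) is thereby held beside the propargylic alkyne of the carbinol (C3–C4), and the unsubstituted C5–C6 edge corresponds to acetylene. In the intermediates Cq is the only stereocentre; it is formed racemic and is erased when the quinone methide is unveiled.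

## Logic of the disconnections

**14 to 13.** The double bond from Cq to the dienone ring and the three phenolic O–H bonds of 14 are retraced to a Cq–OH bond and three O–CH3 bonds in 13. A hydroxyl on Cq plus a para oxygen on one of its aryl groups is a latent quinone methide, so the electrophilic chromophore need exist only at the very end. The gain is a neutral, robust carbinol whose masked phenols cannot interfere with organometallic or palladium chemistry. The demand is that one Lewis acid removes three methyl groups and ionises Cq without adding across the triple bond or closing a fluorene ring onto the C4 aryl group.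

**13 to 12 and 1.** The C2–C(sp) bond is cut. The arylethynyl group is the one substituent of ring A that cannot be carried through an alkyne cyclotrimerisation, so it is attached afterwards, and 1 is used a second time, which keeps the building blocks at four. The demand is a cross-coupling at a carbon flanked by a methyl group and the triaryl carbinol, next to a free tertiary hydroxyl.

**12 to 11.** The O–S bond is cut to reveal the C2 phenol. The demand is sulfonylation of the phenol only, under conditions that do not ionise the carbinol.

**11 to 10.** The C2–O bond is traced back to a C2–Si bond and the carbinol O–H to an O–Si bond on the same silicon atom. The phenol and the Cq hydroxyl are exactly the two groups a 2,1-benzoxasilole releases on oxidation, so the tether that directs the ring construction also marks C2 for the later coupling and protects the carbinol. The demand is oxidation of a hindered aryl–silicon bond without protodesilylation.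

**10 to 8 and 9.** Three bonds of ring A are cut: C2–C3, C4–C5 and C6–C1. This opens ring A and the oxasilole ring together and turns a tetrasubstituted arene into an acyclic diyne in which Cq already holds all of its carbon substituents, plus the simplest alkyne. The forward step must join a diyne substituted at both outer carbons with 9 faster than 9 reacts with itself, and must not ionise the doubly benzylic propargylic C–O bond.

**8 to 1, 2, 3 and 4.** The Cq–C(sp) bond, the O–Si bond and the Si–C(sp) bond are cut. Each is a polar bond formed from a commercial nucleophile and electrophile, and the three can be made in one flask through 5, 6 and 7. The forward sequence requires that the hindered alkoxide 6 displaces only one chloride of 3, which its bulk ensures. The small methyl groups on silicon are kept because a bulkier silicon centre would not accept a tertiary alkoxide and would slow the later oxidation.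

## Other disconnections considered

**Alternative 1:** The cut runs through C6–C1 and C3–C4 and divides ring A into a C1–C2–C3 piece and a C4–C5–C6 piece. In the forward sense TiCl4 would condense the 1,3-bis(silyloxy)diene A1, a masked 1,3-dicarbonyl dianion, with the 3-methoxyenone A2. The terminal carbon of A1 adds in conjugate fashion to the methoxy-bearing carbon of A2 (C6–C1), the central carbon of A1 attacks the ketone (C3–C4), and loss of methanol and water should aromatise the ring to the salicylate A3.
- In favour: cheap acyclic partners, no transition metal, no gas, and regiochemistry that follows from the polarity of the two three-carbon units.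
- Against: Cq arrives only as an ester carbon wedged between two ortho substituents and must still receive two different aryl groups, which means passing through a diaryl ketone at the most hindered site. The C2 alkyne still has to be coupled through the triflate.
- Structure: A3 holds the methyl group, the C2 oxygen and the C4 aryl group correctly but leaves Cq two carbon–carbon bonds short, whereas 10 leaves the key step with Cq complete.
- Mechanism: both ring constructions are regiochemically unambiguous, one by polarity and one by tether, so the plans are equal on that point. The alternative is better in that the C2 oxygen appears directly as a phenol, with no aryl–silicon oxidation (step 3 of the chosen plan).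
- Step economy: it is the weaker plan. Two to three steps lead to A1 and A2, then the condensation, then roughly six more operations (triflation, alkynylation, ester to ketone, second aryl addition, demethylation), against six steps in all for the chosen route.

**Alternative 2:** Ring A is bought as a fluoroarene, and the cuts are the C4–aryl bond and the C3–Cq bond. In the forward sense the aryllithium A5 would deprotonate the fluoroarene A4 at C4 and loss of fluoride would give the aryne A6. A second equivalent of A5 would add at C4 under the inductive direction of the C2 alkynyl group, and the C3 aryllithium A7 would be trapped by 2 to give the carbinol A8, which is the same compound as 13.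
- In favour: three components are joined in one flask, the alkyne is attached while C2 is still unhindered (a clear advantage over step 5 of the chosen plan), and A8 is one step from 14.
- Against: the regiochemistry of the aryne addition rests on a polarisation effect and not on a covalent constraint. A5 in excess competes with A7 for 2, A7 is flanked by two ortho groups and must add to a diaryl ketone, and A5 can also add to the triple bond or metalate the benzylic methyl group.
- Structure: the alternative forms the most crowded bond, C3–Cq, intermolecularly and last, whereas the chosen plan completes Cq first and builds ring A around it.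
- Mechanism: it is a kinetically controlled cascade with several competing nucleophile–electrophile pairings, against a catalytic, tether-directed cycloaddition in which only one connectivity is possible.
- Step economy: with one coupling to reach A4 the whole synthesis would take about three steps, so this alternative is better than the chosen route. Because both plans meet at 13, it is kept as the contingency for the key step.

**Alternative 3:** The cuts are C1–C2 and C3–C4, which divide ring A into a four-carbon diene (C4, C5, C6, C1) and a two-carbon dienophile (C2, C3). In the forward sense the E,E diene A9 would add thermally across the ketone-activated triple bond of the diynone A10 to give the cis-cyclohexa-1,4-diene A11. Dehydrogenation would then give the benzophenone A12, addition of A5 to its ketone would give 13, and demethylation would finish.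
- In favour: one cycloaddition brings all four substituents of ring A, the alkyne included, so there is no late coupling at a crowded carbon, which is better than the chosen plan on that point. No metal is needed for the ring construction.
- Against: both termini of A9 are substituted, and the aryl and methyl groups direct in opposite senses, so the orientation is a preference and not a certainty. A10 offers a second triple bond and is prone to polymerise on heating. Two stereocentres are made only to be destroyed. Cq leaves the key step as a ketone, one aryl group short, and that ketone sits between two ortho substituents.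
- Structure: the chosen plan delivers an aromatic ring with Cq complete, the alternative a dihydroarene with Cq incomplete.
- Mechanism: the alternative relies on frontier-orbital regiocontrol, the chosen plan on a tether.
- Step economy: about equal. One step to A9, two to A10, then four more, against six.

Key step: step 2

Remark: ring A is numbered C1 (methyl), C2 (alkynyl), C3 (bearing Cq), C4 (oxygenated aryl), C5 and C6 (H). All chiral intermediates are racemic, and each SMILES shows one enantiomer of the racemate.

## Route

**Step 1**
Reactants: 1 4-ethynylanisole (1-ethynyl-4-methoxybenzene); 2 4-methoxybenzophenone; 3 dichlorodimethylsilane; 4 prop-1-yn-1-ylmagnesium bromide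
Product: 8 rac-{[1,3-bis(4-methoxyphenyl)-1-phenylprop-2-yn-1-yl]oxy}(dimethyl)(prop-1-yn-1-yl)silane, via lithium acetylide 5 (not isolated), via lithium alkoxide 6 (not isolated), via chlorosilyl ether 7 (not isolated)
Conditions: n-BuLi, THF, −78 °C; 2, −78 → 0 °C; Me2SiCl2 (3 equiv), −78 °C → rt, volatiles removed; MeC≡CMgBr, THF, 0 °C → rt
Reagents that add atoms: none
Why: 1,2-Addition of a lithium acetylide to a non-enolisable diaryl ketone gives the tertiary propargylic alkoxide, which is too hindered to displace more than one chloride of Me2SiCl2; the remaining Si–Cl bond is then substituted by the alkynyl Grignard reagent (nucleophilic substitution at silicon). Cq is formed without facial control and is racemic, which is of no consequence because it becomes sp2 in step 6.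

**Step 2**
Reactants: 8 rac-{[1,3-bis(4-methoxyphenyl)-1-phenylprop-2-yn-1-yl]oxy}(dimethyl)(prop-1-yn-1-yl)silane; 9 acetylene
Product: 10 rac-3,4-bis(4-methoxyphenyl)-1,1,7-trimethyl-3-phenyl-1,3-dihydro-2,1-benzoxasilole
Conditions: Cp*RuCl(cod) (5–10 mol %), HC≡CH (1 atm), ClCH2CH2Cl, rt → 60 °C
Reagents that add atoms: none
Why: After loss of cod, Cp*RuCl binds both triple bonds of 8 and oxidative cyclisation joins their inner carbons (C2–C3), giving a ruthenacyclopentadiene in which ruthenium holds C1 and C4 and the five-membered oxasilole ring (Si, O, Cq, C3, C2) is already closed. Acetylene 9 then coordinates and inserts, and reductive elimination forms C4–C5 and C6–C1, closes ring A and returns the catalyst; every atom of 8 and 9 is kept. The closest known reaction type is the Cp*RuCl-catalysed (2+2+2) cycloaddition of 1,6-diynes, boron- and silicon-tethered ones among them, with a monoalkyne. As to mode of closure, the oxasilole ring closes by metal-templated C–C coupling of two alkynes held three atoms apart, and ring A closes by (2+2+2) cycloaddition with two edges from 8 and one from 9. No stereocentre is formed; Cq is a racemic spectator. The step needs regiocontrol and chemoselectivity: the Si–O tether allows only one mutual orientation of the two tethered alkynes, so methyl, silicon, Cq and the anisyl group must end on C1 to C4 in that order, and cross-reaction should win over trimerisation of 9 because the first C–C bond forms intramolecularly, helped by the gem-diaryl (Thorpe–Ingold) effect at Cq. Acetylene is the smallest possible third partner, which matters because both outer alkyne carbons of 8 are substituted, and the neutral catalyst should not ionise the doubly benzylic propargylic C–O bond as a cationic Lewis-acidic metal might.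

**Step 3**
Reactants: 10 rac-3,4-bis(4-methoxyphenyl)-1,1,7-trimethyl-3-phenyl-1,3-dihydro-2,1-benzoxasilole
Product: 11 rac-2-[hydroxy(4-methoxyphenyl)(phenyl)methyl]-4'-methoxy-4-methylbiphenyl-3-ol
Conditions: 30 % aq. H2O2, KHCO3, THF/MeOH, rt → 50 °C
Reagents that add atoms: hydrogen peroxide, OO
Why: Tamao oxidation: the alkoxy group on silicon and the strain of the five-membered ring make silicon receptive to hydroperoxide, the aryl group migrates from silicon to oxygen, and hydrolysis of the two Si–O bonds releases the C2 phenol and the Cq hydroxyl. Aryl methyl ethers and the tertiary carbinol are inert to buffered peroxide, and the stereocentre is not touched.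

**Step 4**
Reactants: 11 rac-2-[hydroxy(4-methoxyphenyl)(phenyl)methyl]-4'-methoxy-4-methylbiphenyl-3-ol
Product: 12 rac-2-[hydroxy(4-methoxyphenyl)(phenyl)methyl]-4'-methoxy-4-methylbiphenyl-3-yl trifluoromethanesulfonate
Conditions: PhNTf2, Et3N, DMAP (cat.), CH2Cl2, rt
Reagents that add atoms: N-phenylbis(trifluoromethanesulfonimide), O=S(=O)(N(c1ccccc1)S(=O)(=O)C(F)(F)F)C(F)(F)F
Why: O-Sulfonylation (triflation) of a phenol: only the phenol is acidic enough to be activated by the amine, and the tertiary triaryl carbinol is too hindered to attack the bulky triflimide. The mild triflyl donor avoids the ionisation at Cq that triflic anhydride could cause.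

**Step 5**
Reactants: 12 rac-2-[hydroxy(4-methoxyphenyl)(phenyl)methyl]-4'-methoxy-4-methylbiphenyl-3-yl trifluoromethanesulfonate; 1 4-ethynylanisole
Product: 13 rac-(4-methoxyphenyl){4'-methoxy-3-[(4-methoxyphenyl)ethynyl]-4-methylbiphenyl-2-yl}(phenyl)methanol
Conditions: PdCl2(PPh3)2 (cat.), CuI (cat.), n-Bu4NI, Et3N, DMF, 70 °C
Reagents that add atoms: none
Why: Sonogashira coupling: oxidative addition of the aryl triflate to zerovalent palladium (assisted by iodide), transmetallation from the alkynylcopper CuC≡CAr formed from 1 and CuI, and reductive elimination form the C2–C(sp) bond. The amine is too weak a base to deprotonate the tertiary hydroxyl, so the carbinol can be carried unprotected.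

**Step 6**
Reactants: 13 rac-(4-methoxyphenyl){4'-methoxy-3-[(4-methoxyphenyl)ethynyl]-4-methylbiphenyl-2-yl}(phenyl)methanol
Product: 14 selaginellin A, 4-[{4'-hydroxy-3-[(4-hydroxyphenyl)ethynyl]-4-methylbiphenyl-2-yl}(phenyl)methylidene]cyclohexa-2,5-dien-1-one
Conditions: BBr3 (excess), CH2Cl2, −78 → 0 °C; aq. NaHCO3
Reagents that add atoms: none
Why: Lewis-acid cleavage of aryl methyl ethers with BBr3 combined with dehydration: the carbinol is ionised at Cq, the methyl group on the oxygen conjugated to the cationic centre is lost to bromide to give the quinone methide directly, and the two remaining methyl ethers are cleaved in the usual way before aqueous work-up frees the phenols. The internal diarylalkyne should survive at low temperature, and the stereocentre disappears as Cq becomes sp2.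

## Compound list

1 | 4-ethynylanisole (1-ethynyl-4-methoxybenzene) | C#Cc1ccc(OC)cc1 | starting material
2 | 4-methoxybenzophenone | COc1ccc(cc1)C(=O)c1ccccc1 | starting material
3 | dichlorodimethylsilane | C[Si](C)(Cl)Cl | starting material
4 | prop-1-yn-1-ylmagnesium bromide | CC#C[Mg]Br | starting material
5 | [(4-methoxyphenyl)ethynyl]lithium | [Li]C#Cc1ccc(OC)cc1 | intermediate
6 | rac-lithium 1,3-bis(4-methoxyphenyl)-1-phenylprop-2-yn-1-olate | [Li]O[C@](c1ccccc1)(c1ccc(OC)cc1)C#Cc1ccc(OC)cc1 | intermediate
7 | rac-chloro{[1,3-bis(4-methoxyphenyl)-1-phenylprop-2-yn-1-yl]oxy}dimethylsilane | C[Si](C)(Cl)O[C@](c1ccccc1)(c1ccc(OC)cc1)C#Cc1ccc(OC)cc1 | intermediate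
8 | rac-{[1,3-bis(4-methoxyphenyl)-1-phenylprop-2-yn-1-yl]oxy}(dimethyl)(prop-1-yn-1-yl)silane | CC#C[Si](C)(C)O[C@](c1ccccc1)(c1ccc(OC)cc1)C#Cc1ccc(OC)cc1 | intermediate
9 | acetylene | C#C | starting material
10 | rac-3,4-bis(4-methoxyphenyl)-1,1,7-trimethyl-3-phenyl-1,3-dihydro-2,1-benzoxasilole | Cc1ccc(-c2ccc(OC)cc2)c2c1[Si](C)(C)O[C@]2(c1ccccc1)c1ccc(OC)cc1 | intermediate
11 | rac-2-[hydroxy(4-methoxyphenyl)(phenyl)methyl]-4'-methoxy-4-methylbiphenyl-3-ol | Cc1ccc(-c2ccc(OC)cc2)c(c1O)[C@@](O)(c1ccccc1)c1ccc(OC)cc1 | intermediate
12 | rac-2-[hydroxy(4-methoxyphenyl)(phenyl)methyl]-4'-methoxy-4-methylbiphenyl-3-yl trifluoromethanesulfonate | Cc1ccc(-c2ccc(OC)cc2)c(c1OS(=O)(=O)C(F)(F)F)[C@@](O)(c1ccccc1)c1ccc(OC)cc1 | intermediate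
13 | rac-(4-methoxyphenyl){4'-methoxy-3-[(4-methoxyphenyl)ethynyl]-4-methylbiphenyl-2-yl}(phenyl)methanol | Cc1ccc(-c2ccc(OC)cc2)c([C@@](O)(c2ccccc2)c2ccc(OC)cc2)c1C#Cc1ccc(OC)cc1 | intermediate
14 | selaginellin A, 4-[{4'-hydroxy-3-[(4-hydroxyphenyl)ethynyl]-4-methylbiphenyl-2-yl}(phenyl)methylidene]cyclohexa-2,5-dien-1-one | Cc1ccc(-c2ccc(O)cc2)c(C(=C2C=CC(=O)C=C2)c2ccccc2)c1C#Cc1ccc(O)cc1 | target

## Step count and least certain steps

Total step count: 6. Longest linear sequence: 6 steps (1 and 2 to 8, then 10, 11, 12, 13, 14); 1 is used a second time in step 5.

**Step 2 (key step).** The oxidative cyclisation at ruthenium may be slow because both outer alkyne carbons of 8 are substituted and the propargylic carbon is quaternary. Oligomerisation of acetylene and decay of the catalyst would then take over, and traces of water would hydrolyse the Si–O tether before the ring forms. The fallback sets out from 1 and 2 and returns at 13; ring A is bought instead of built. Sonogashira coupling of 1 with 2-bromo-1-fluoro-3-methylbenzene F1 (PdCl2(PPh3)2, CuI, Et3N, 70 °C) would give 1-fluoro-2-[(4-methoxyphenyl)ethynyl]-3-methylbenzene F2. (4-Methoxyphenyl)lithium F4, made from 1-bromo-4-methoxybenzene F3 and n-BuLi in THF, is then used in excess. One equivalent removes the proton at C4 next to fluorine, and loss of fluoride gives 3-[(4-methoxyphenyl)ethynyl]-4-methyl-1,2-didehydrobenzene F5. A second equivalent adds at C4 to give {4'-methoxy-3-[(4-methoxyphenyl)ethynyl]-4-methylbiphenyl-2-yl}lithium F6, which is trapped in the same flask by 2 to give 13 after aqueous work-up. Steps 3 to 5 fall away and step 6 follows unchanged.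

**Step 5.** Oxidative addition at a triflate flanked by a methyl group and the triaryl carbinol may be slow, so that base-induced cleavage of the S–O bond and oxidative dimerisation of 1 compete. Once the triple bond is in place, copper or base may also promote addition of the neighbouring tertiary hydroxyl across it. The fallback sets out from 12 and 1 and returns at 13; the alkynyl group is delivered from a preformed organozinc instead of a catalytic alkynylcopper. Deprotonation of 1 with n-BuLi and transmetallation with ZnCl2 gives chloro[(4-methoxyphenyl)ethynyl]zinc F7. An excess, of which the first equivalent converts the hydroxyl of 12 into an unreactive zinc alkoxide, is coupled with 12 under Pd2(dba)3/XPhos in THF at 60 °C (Negishi coupling), with no copper, amine or carbonate present, to give 13 after work-up.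

**Step 3.** Attack of hydroperoxide on a silicon atom shielded by the C1 methyl group and the quaternary Cq may be slow, and ipso-protonation of the aryl–silicon bond in the basic aqueous medium would then replace oxidation by protodesilylation. On contact with acid the product may also lose water toward an ortho-quinone methide. The fallback sets out from 6 (made from 1 and 2 as in step 1), 4 and 9 and returns at 11; the tether atom is changed from silicon to boron, whose bond to carbon is oxidised far more easily. Protonation of 6 gives rac-1,3-bis(4-methoxyphenyl)-1-phenylprop-2-yn-1-ol F8. Diisopropyl prop-1-yn-1-ylboronate F9 (from 4 and B(OiPr)3, then anhydrous HCl) exchanges one isopropoxy group with F8 in the flask to give the mixed boronate rac-isopropyl 1,3-bis(4-methoxyphenyl)-1-phenylprop-2-yn-1-yl prop-1-yn-1-ylboronate F10. With 9 and Cp*RuCl(cod) in ClCH2CH2Cl this should undergo the same (2+2+2) cycloaddition to rac-1-isopropoxy-3,4-bis(4-methoxyphenyl)-7-methyl-3-phenyl-1,3-dihydro-2,1-benzoxaborole F11, and NaOH/H2O2 then gives 11.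

**Step 6.** Ionisation at Cq in the presence of a strong Lewis acid may be followed by Friedel–Crafts closure onto the C4 aryl ring (fluorene formation), and HBr generated in the flask may add across the electron-rich triple bond. Incomplete cleavage of the third ether is the milder failure. The fallback sets out from 3, 4 and 9, which are used unchanged, and returns at 14; the three phenols are carried as benzyl ethers. 1-(Benzyloxy)-4-ethynylbenzene F12 and [4-(benzyloxy)phenyl](phenyl)methanone F13 replace 1 and 2 in steps 1 to 5. They give in turn the tethered diyne rac-({1,3-bis[4-(benzyloxy)phenyl]-1-phenylprop-2-yn-1-yl}oxy)(dimethyl)(prop-1-yn-1-yl)silane F14, the benzoxasilole rac-3,4-bis[4-(benzyloxy)phenyl]-1,1,7-trimethyl-3-phenyl-1,3-dihydro-2,1-benzoxasilole F15, the phenol rac-4'-(benzyloxy)-2-{[4-(benzyloxy)phenyl](hydroxy)(phenyl)methyl}-4-methylbiphenyl-3-ol F16, its triflate F17 and the alkynyl carbinol rac-[4-(benzyloxy)phenyl][4'-(benzyloxy)-3-{[4-(benzyloxy)phenyl]ethynyl}-4-methylbiphenyl-2-yl](phenyl)methanol F18. BCl3 with pentamethylbenzene as cation scavenger in CH2Cl2 at −78 °C then removes the three benzyl groups and ionises Cq, at a temperature at which neither ring closure onto the C4 aryl group nor addition to the alkyne should occur, and work-up gives 14.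

## Further compounds

F1 | step 2 | 2-bromo-1-fluoro-3-methylbenzene | Cc1cccc(F)c1Br
F2 | step 2 | 1-fluoro-2-[(4-methoxyphenyl)ethynyl]-3-methylbenzene | Cc1cccc(F)c1C#Cc1ccc(OC)cc1
F3 | step 2 | 1-bromo-4-methoxybenzene | COc1ccc(Br)cc1
F4 | step 2 | (4-methoxyphenyl)lithium | [Li]c1ccc(OC)cc1
F5 | step 2 | 3-[(4-methoxyphenyl)ethynyl]-4-methyl-1,2-didehydrobenzene | CC1=C(C#Cc2ccc(OC)cc2)C#CC=C1
F6 | step 2 | {4'-methoxy-3-[(4-methoxyphenyl)ethynyl]-4-methylbiphenyl-2-yl}lithium | Cc1ccc(-c2ccc(OC)cc2)c([Li])c1C#Cc1ccc(OC)cc1
F7 | step 5 | chloro[(4-methoxyphenyl)ethynyl]zinc | Cl[Zn]C#Cc1ccc(OC)cc1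
F8 | step 3 | rac-1,3-bis(4-methoxyphenyl)-1-phenylprop-2-yn-1-ol | O[C@](c1ccccc1)(c1ccc(OC)cc1)C#Cc1ccc(OC)cc1
F9 | step 3 | diisopropyl prop-1-yn-1-ylboronate | CC#CB(OC(C)C)OC(C)C
F10 | step 3 | rac-isopropyl 1,3-bis(4-methoxyphenyl)-1-phenylprop-2-yn-1-yl prop-1-yn-1-ylboronate | CC#CB(OC(C)C)O[C@](c1ccccc1)(c1ccc(OC)cc1)C#Cc1ccc(OC)cc1
F11 | step 3 | rac-1-isopropoxy-3,4-bis(4-methoxyphenyl)-7-methyl-3-phenyl-1,3-dihydro-2,1-benzoxaborole | Cc1ccc(-c2ccc(OC)cc2)c2c1B(OC(C)C)O[C@]2(c1ccccc1)c1ccc(OC)cc1
F12 | step 6 | 1-(benzyloxy)-4-ethynylbenzene | C#Cc1ccc(OCc2ccccc2)cc1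
F13 | step 6 | [4-(benzyloxy)phenyl](phenyl)methanone | O=C(c1ccccc1)c1ccc(OCc2ccccc2)cc1
F14 | step 6 | rac-({1,3-bis[4-(benzyloxy)phenyl]-1-phenylprop-2-yn-1-yl}oxy)(dimethyl)(prop-1-yn-1-yl)silane | CC#C[Si](C)(C)O[C@](c1ccccc1)(c1ccc(OCc2ccccc2)cc1)C#Cc1ccc(OCc2ccccc2)cc1
F15 | step 6 | rac-3,4-bis[4-(benzyloxy)phenyl]-1,1,7-trimethyl-3-phenyl-1,3-dihydro-2,1-benzoxasilole | Cc1ccc(-c2ccc(OCc3ccccc3)cc2)c2c1[Si](C)(C)O[C@]2(c1ccccc1)c1ccc(OCc2ccccc2)cc1
F16 | step 6 | rac-4'-(benzyloxy)-2-{[4-(benzyloxy)phenyl](hydroxy)(phenyl)methyl}-4-methylbiphenyl-3-ol | Cc1ccc(-c2ccc(OCc3ccccc3)cc2)c(c1O)[C@@](O)(c1ccccc1)c1ccc(OCc2ccccc2)cc1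
F17 | step 6 | rac-4'-(benzyloxy)-2-{[4-(benzyloxy)phenyl](hydroxy)(phenyl)methyl}-4-methylbiphenyl-3-yl trifluoromethanesulfonate | Cc1ccc(-c2ccc(OCc3ccccc3)cc2)c(c1OS(=O)(=O)C(F)(F)F)[C@@](O)(c1ccccc1)c1ccc(OCc2ccccc2)cc1
F18 | step 6 | rac-[4-(benzyloxy)phenyl][4'-(benzyloxy)-3-{[4-(benzyloxy)phenyl]ethynyl}-4-methylbiphenyl-2-yl](phenyl)methanol | Cc1ccc(-c2ccc(OCc3ccccc3)cc2)c([C@@](O)(c2ccccc2)c2ccc(OCc3ccccc3)cc2)c1C#Cc1ccc(OCc2ccccc2)cc1
A1 | alternative 1 | 1-methoxy-1,3-bis(trimethylsilyloxy)penta-1,3-diene (double-bond geometry not defined) | COC(O[Si](C)(C)C)=CC(O[Si](C)(C)C)=CC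
A2 | alternative 1 | (2E)-3-methoxy-1-(4-methoxyphenyl)prop-2-en-1-one | CO/C=C/C(=O)c1ccc(OC)cc1
A3 | alternative 1 | methyl 2-hydroxy-6-(4-methoxyphenyl)-3-methylbenzoate | COC(=O)c1c(O)c(C)ccc1-c1ccc(OC)cc1
A4 | alternative 2 | 1-fluoro-2-[(4-methoxyphenyl)ethynyl]-3-methylbenzene | Cc1cccc(F)c1C#Cc1ccc(OC)cc1
A5 | alternative 2 | (4-methoxyphenyl)lithium | [Li]c1ccc(OC)cc1
A6 | alternative 2 | 3-[(4-methoxyphenyl)ethynyl]-4-methyl-1,2-didehydrobenzene | CC1=C(C#Cc2ccc(OC)cc2)C#CC=C1
A7 | alternative 2 | {4'-methoxy-3-[(4-methoxyphenyl)ethynyl]-4-methylbiphenyl-2-yl}lithium | Cc1ccc(-c2ccc(OC)cc2)c([Li])c1C#Cc1ccc(OC)cc1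
A8 | alternative 2 | rac-(4-methoxyphenyl){4'-methoxy-3-[(4-methoxyphenyl)ethynyl]-4-methylbiphenyl-2-yl}(phenyl)methanol | Cc1ccc(-c2ccc(OC)cc2)c([C@@](O)(c2ccccc2)c2ccc(OC)cc2)c1C#Cc1ccc(OC)cc1
A9 | alternative 3 | 1-methoxy-4-[(1E,3E)-penta-1,3-dien-1-yl]benzene | C/C=C/C=C/c1ccc(OC)cc1
A10 | alternative 3 | 5-(4-methoxyphenyl)-1-phenylpenta-2,4-diyn-1-one | O=C(C#CC#Cc1ccc(OC)cc1)c1ccccc1
A11 | alternative 3 | rac-cis-{6-(4-methoxyphenyl)-2-[(4-methoxyphenyl)ethynyl]-3-methylcyclohexa-1,4-dien-1-yl}(phenyl)methanone | C[C@@H]1C=C[C@H](c2ccc(OC)cc2)C(C(=O)c2ccccc2)=C1C#Cc1ccc(OC)cc1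
A12 | alternative 3 | {4'-methoxy-3-[(4-methoxyphenyl)ethynyl]-4-methylbiphenyl-2-yl}(phenyl)methanone | Cc1ccc(-c2ccc(OC)cc2)c(C(=O)c2ccccc2)c1C#Cc1ccc(OC)cc1
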